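The numbers in the tables were generated by integration on assumed constants, noise included.

Time was the first setting I weighed: in the blue run the tris adduct read 14.6% at 5.00 h and 4.1% at 20.0 h, while the tetra adduct read 1.2%, so by hand I expected a late reading to cost tris adduct.

| flask | substrate | reagent | remark | time |
|---|---|---|---|---|
| blue | 10 mM | 1.5 equiv | run made earlier |  |
| violet | 10 mM | 2.2 equiv | run made earlier |  |
| Sunday's | 10 mM | 1.50 equiv | everything together at the start | 30 h |
| Tuesday's | 10 mM (in portions, 4, over 20 h) | 1.50 equiv | first portion at the start, last at 20 h | 30 h |
| Saturday's | 10 mM | 1.50 equiv (fed, over 20 h) | all else is in the flask from the start; the feed brings no volume worth counting | 30 h |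
| Thursday's | 10 mM (fed, over 20 h) | 1.50 equiv | all else is in the flask from the start; the feed brings no volume worth counting | 30 h |

| run | time / h | tris adduct / % | tetra adduct / % |
|---|---|---|---|
| blue | 5.00 | 14.6 | 0 |
| blue | 10.0 | 10.7 | 0.8 |
| blue | 15.0 | 6.8 | 1.2 |
| blue | 20.0 | 4.1 | 1.2 |
| violet | 0.250 | 0 | 0 |
| violet | 0.500 | 2.8 | 0.4 |
| violet | 1.33 | 13.5 | 0.2 |
| violet | 3.00 | 25.1 | 2.0 |

(readings scatter by 0.5 percentage points)



- which flask leads in share of tris adduct in tris adduct plus tetra adduct ("all alike" within 1.5 percentage points) (Sunday's / Tuesday's / Saturday's / Thursday's / all alike)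
- share of tris adduct in tris adduct plus tetra adduct at the end, Sunday's
- share of tris adduct in tris adduct plus tetra adduct at the end, Tuesday's
- share of tris adduct in tris adduct plus tetra adduct at the end, Saturday's
- share of tris adduct in tris adduct plus tetra adduct at the end, Thursday's

The amount of reagent came next. The violet run, with 2.2 equiv, read 25.1% tris adduct and 2.0% tetra adduct at 3.00 h, so the way to tris adduct looked quick. I assumed that way complete, with each substrate taking 3 reagent, as the name says, and reckoned with the reagent it leaves free:

cover = c(reagent) / (3 · c(substrate))

Sunday's: cover = 0.500

Tuesday's, first portion: cover = 2.00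

This cover is the reagent in the flask against what the substrate in the flask can take up. Below one, the reagent falls short of taking the substrate to tris adduct, so for that product reagent is the limiting reagent, and Sunday's stands there, so I expected little tetra adduct, as in the blue run.

The way the substrate goes in came third. Tuesday's first portion stands above one, so I expected its first tris adduct to meet free reagent. Thursday's feed starts with no substrate, and by my reckoning the substrate fed by 10.0 h can just take up the reagent charge. Both should therefore lose share to tetra adduct.

The way the reagent goes in came last. Saturday's feed has delivered the reagent of Sunday's cover of 0.500 only at its end, and I expected its tris adduct to be younger at 30 h. My order was Saturday's, Sunday's, Thursday's, Tuesday's.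

The forecast gave 84% for Saturday's, 72% for Thursday's, 70% for Tuesday's and 56% for Sunday's, which it put lowest, reasoning that “Feeding matters mainly because it makes the tris younger at the end”. Here my order differs from it.

The simulation gave 92.0% for Saturday's, the highest, then 76.1% for Sunday's, 54.2% for Thursday's and 49.7% for Tuesday's.

    tris adduct ⇌ isomer of the product (K = 19.0, k = 0.100 h⁻¹)
    reagent + bis adduct → tris adduct + by-product (k = 150 M⁻¹ h⁻¹)
    reagent + single product → bis adduct + by-product (k = 27.0 M⁻¹ h⁻¹)
    reagent + tris adduct → tetra adduct + by-product (k = 4.80 M⁻¹ h⁻¹)
    substrate + reagent → single product + by-product (k = 100 M⁻¹ h⁻¹)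

Tuesday's, with its first cover of 2.00, held 4.90% tetra adduct at the end, and Saturday's held 0.619%. A neighbouring flask, Saturday's recipe with 2.50 equiv of reagent, has a cover of 0.833, higher than Saturday's but still below one. It ended with 19.2% tris adduct and 4.89% tetra adduct, a share of 79.7%.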